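**Retrosynthetic overview** (indane numbering of the target: C1 carries the arylidene, C2 the 3,5-dihydroxyphenyl group, C3 the 2,4-dihydroxyphenyl group)

1. Target ⇐ its hexabenzyl ether by global O-debenzylation.
2. Hexabenzyl ether ⇐ a (1S)-1-aryl-3-benzyl-1H-indene plus an arylboronic acid: one oxidative Heck reaction installs the C2 aryl group trans and the exocyclic E-alkene.
3. Indene (carbocycle, second ring formed) ⇐ a (2S)-2-aryl-2-benzyl-2H-chromene by a palladium-catalysed ring contraction that trades the C–O stereocentre for the C–C stereocentre and frees the ortho-phenol.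
4. 2H-Chromene (pyran ring, first ring formed) ⇐ a tertiary allylic alcohol by enantioselective C–O ring closure, the only enantio-determining event of the route.
5. Allylic alcohol ⇐ a benzylic Grignard reagent plus a 2′-bromo-2-hydroxychalcone ⇐ brominated 3,5-bis(benzyloxy)acetophenone plus 4-(benzyloxy)salicylaldehyde.

Assumption: the target is the (1E,2S,3S) isomer encoded by the SMILES; the four benzyl-protected aromatic building blocks are bought as catalogue chemicals; the enantiomer of the chiral acid in step 4 is chosen to deliver (2S).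

Step 1
Reactants: 1 1-[3,5-bis(benzyloxy)phenyl]ethan-1-one
Product: 2 1-[3,5-bis(benzyloxy)-2-bromophenyl]ethan-1-one
Conditions: NBS, MeCN, 0 to 25 °C
Reagents that add atoms: N-bromosuccinimide, O=C1CCC(=O)N1Br
Why: Electrophilic aromatic bromination goes to the position that is para to one benzyloxy group and ortho to the other and is less hindered than the site between the two ethers, which gives the single aryl bromide needed as the handle for step 5.

Step 2
Reactants: 2 1-[3,5-bis(benzyloxy)-2-bromophenyl]ethan-1-one; 3 4-(benzyloxy)-2-hydroxybenzaldehyde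
Product: 4 (2E)-1-[3,5-bis(benzyloxy)-2-bromophenyl]-3-[4-(benzyloxy)-2-hydroxyphenyl]prop-2-en-1-one
Conditions: KOH, EtOH, 25 °C; then AcOH
Reagents that add atoms: none
Why: Claisen–Schmidt condensation of the methyl ketone enolate with the non-enolisable aldehyde, followed by dehydration, gives the conjugated E-enone under thermodynamic control, and the aryl bromide and benzyl ethers are inert to hydroxide.

Step 3
Reactants: 4 (2E)-1-[3,5-bis(benzyloxy)-2-bromophenyl]-3-[4-(benzyloxy)-2-hydroxyphenyl]prop-2-en-1-one; 5 1-(benzyloxy)-4-(chloromethyl)-2-methoxybenzene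
Product: 7 racemic (3E)-2-[3,5-bis(benzyloxy)-2-bromophenyl]-1-[4-(benzyloxy)-3-methoxyphenyl]-4-[4-(benzyloxy)-2-hydroxyphenyl]but-3-en-2-ol, via arylmethylmagnesium chloride 6 (not isolated)
Conditions: 5, Mg, THF, 0 °C; then 4, LaCl3·2LiCl, THF, −40 °C; NH4Cl (aq.), neutral work-up
Reagents that add atoms: none
Why: Grignard 1,2-addition is favoured because the phenoxide formed first turns the enone into a vinylogous ester and the oxophilic lanthanum salt activates the carbonyl carbon, which gives the racemic tertiary allylic alcohol whose stereocentre is erased in step 4.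

Step 4
Reactants: 7 racemic (3E)-2-[3,5-bis(benzyloxy)-2-bromophenyl]-1-[4-(benzyloxy)-3-methoxyphenyl]-4-[4-(benzyloxy)-2-hydroxyphenyl]but-3-en-2-ol
Product: 8 (2S)-7-(benzyloxy)-2-{[4-(benzyloxy)-3-methoxyphenyl]methyl}-2-[3,5-bis(benzyloxy)-2-bromophenyl]-2H-chromene
Conditions: (S)-3,3′-bis(2,4,6-triisopropylphenyl)-H8-BINOL N-triflylphosphoramide (5 mol%), toluene, 4 Å MS, −78 °C; filtration through basic Al2O3
Reagents that add atoms: none
Why: Brønsted-acid-catalysed asymmetric allylic etherification (SN1-type) ionises the alcohol to a 1,3-diarylallyl cation paired with the chiral phosphoramide anion that also binds the phenol, so the six-membered C–O ring closure takes place on one face of the cation terminus and both enantiomers of 7 converge on the 2S ether.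

Step 5
Reactants: 8 (2S)-7-(benzyloxy)-2-{[4-(benzyloxy)-3-methoxyphenyl]methyl}-2-[3,5-bis(benzyloxy)-2-bromophenyl]-2H-chromene
Product: 11 5-(benzyloxy)-2-[(1S)-5,7-bis(benzyloxy)-3-{[4-(benzyloxy)-3-methoxyphenyl]methyl}-1H-inden-1-yl]phenol, via aryllithium 9 (not isolated), via arylzinc chloride 10 (not isolated)
Conditions: n-BuLi, THF, −78 °C; ZnCl2, −78 to 0 °C; Pd(PPh3)4 (5 mol%), 25 °C; NH4Cl (aq.)
Reagents that add atoms: none
Why: Proposed new method: an intramolecular Negishi-type allyl–aryl coupling with allylic transposition, in which zerovalent palladium ionises the allylic C–O bond anti (the zinc, chelated to the ether oxygen, acts as internal Lewis acid), the aryl group passes from zinc to palladium and is delivered syn to the distal allyl terminus through a six-membered palladacycle; only the allyl isomer that has the arene cis to that terminus can close the five-membered ring, so the new C–C bond forms on the face the arene occupied in 8 and 2S is translated into 1S while the phenol is released; the closest known reaction type is the stereospecific palladium- or nickel-catalysed coupling of allylic aryl ethers and carbonates with aryl-zinc or aryl-magnesium reagents, which runs with inversion then retention.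

Step 6
Reactants: 11 5-(benzyloxy)-2-[(1S)-5,7-bis(benzyloxy)-3-{[4-(benzyloxy)-3-methoxyphenyl]methyl}-1H-inden-1-yl]phenol; 12 [3,5-bis(benzyloxy)phenyl]boronic acid
Product: 13 5-(benzyloxy)-2-[(1S,2S,3E)-5,7-bis(benzyloxy)-2-[3,5-bis(benzyloxy)phenyl]-3-{[4-(benzyloxy)-3-methoxyphenyl]methylidene}-2,3-dihydro-1H-inden-1-yl]phenol
Conditions: Pd(OAc)2 (10 mol%), 2,9-dimethyl-1,10-phenanthroline (12 mol%), O2 (1 atm), amine-free DMF, 50 °C
Reagents that add atoms: none
Why: In this base-free oxidative Heck reaction the arylpalladium species, formed by transmetalation from boron to divalent palladium, adds across the C2=C3 bond from the face opposite the C1 aryl group (C2 set S, trans), and because the ring hydrogen at C2 is then anti to palladium, syn β-hydride elimination can only take a benzylic hydrogen and gives the exocyclic E-alkene without touching C1.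

Step 7
Reactants: 13 5-(benzyloxy)-2-[(1S,2S,3E)-5,7-bis(benzyloxy)-2-[3,5-bis(benzyloxy)phenyl]-3-{[4-(benzyloxy)-3-methoxyphenyl]methylidene}-2,3-dihydro-1H-inden-1-yl]phenol
Product: 14 (1E,2S,3S)-2-(3,5-dihydroxyphenyl)-3-(2,4-dihydroxyphenyl)-1-[(4-hydroxy-3-methoxyphenyl)methylidene]-2,3-dihydro-1H-indene-4,6-diol
Conditions: BCl3, C6HMe5, CH2Cl2, −78 °C; H2O
Reagents that add atoms: none
Why: Lewis-acid ether cleavage removes the six benzyl groups as benzyl cations that pentamethylbenzene traps by Friedel–Crafts alkylation, at a temperature at which the aryl methyl ether, the styrenic alkene and both stereocentres are left untouched.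

**Compound list**

1 | 1-[3,5-bis(benzyloxy)phenyl]ethan-1-one | CC(=O)c1cc(OCc2ccccc2)cc(OCc2ccccc2)c1 | starting material
2 | 1-[3,5-bis(benzyloxy)-2-bromophenyl]ethan-1-one | CC(=O)c1cc(OCc2ccccc2)cc(OCc2ccccc2)c1Br | intermediate
3 | 4-(benzyloxy)-2-hydroxybenzaldehyde | O=Cc1ccc(OCc2ccccc2)cc1O | starting material
4 | (2E)-1-[3,5-bis(benzyloxy)-2-bromophenyl]-3-[4-(benzyloxy)-2-hydroxyphenyl]prop-2-en-1-one | O=C(/C=C/c1ccc(OCc2ccccc2)cc1O)c1cc(OCc2ccccc2)cc(OCc2ccccc2)c1Br | intermediate
5 | 1-(benzyloxy)-4-(chloromethyl)-2-methoxybenzene | COc1cc(CCl)ccc1OCc1ccccc1 | starting material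
6 | {[4-(benzyloxy)-3-methoxyphenyl]methyl}magnesium chloride | COc1cc(C[Mg]Cl)ccc1OCc1ccccc1 | intermediate
7 | racemic (3E)-2-[3,5-bis(benzyloxy)-2-bromophenyl]-1-[4-(benzyloxy)-3-methoxyphenyl]-4-[4-(benzyloxy)-2-hydroxyphenyl]but-3-en-2-ol | OC(Cc1ccc(OCc2ccccc2)c(OC)c1)(/C=C/c1ccc(OCc2ccccc2)cc1O)c1cc(OCc2ccccc2)cc(OCc2ccccc2)c1Br | intermediate
8 | (2S)-7-(benzyloxy)-2-{[4-(benzyloxy)-3-methoxyphenyl]methyl}-2-[3,5-bis(benzyloxy)-2-bromophenyl]-2H-chromene | O(Cc1ccccc1)c1ccc2C=C[C@@](Cc3ccc(OCc4ccccc4)c(OC)c3)(c3cc(OCc4ccccc4)cc(OCc4ccccc4)c3Br)Oc2c1 | intermediate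
9 | {2,4-bis(benzyloxy)-6-[(2S)-7-(benzyloxy)-2-{[4-(benzyloxy)-3-methoxyphenyl]methyl}-2H-chromen-2-yl]phenyl}lithium | O(Cc1ccccc1)c1ccc2C=C[C@@](Cc3ccc(OCc4ccccc4)c(OC)c3)(c3cc(OCc4ccccc4)cc(OCc4ccccc4)c3[Li])Oc2c1 | intermediate
10 | {2,4-bis(benzyloxy)-6-[(2S)-7-(benzyloxy)-2-{[4-(benzyloxy)-3-methoxyphenyl]methyl}-2H-chromen-2-yl]phenyl}zinc chloride | O(Cc1ccccc1)c1ccc2C=C[C@@](Cc3ccc(OCc4ccccc4)c(OC)c3)(c3cc(OCc4ccccc4)cc(OCc4ccccc4)c3[Zn]Cl)Oc2c1 | intermediate
11 | 5-(benzyloxy)-2-[(1S)-5,7-bis(benzyloxy)-3-{[4-(benzyloxy)-3-methoxyphenyl]methyl}-1H-inden-1-yl]phenol | Oc1cc(OCc2ccccc2)ccc1[C@@H]1C=C(Cc2ccc(OCc3ccccc3)c(OC)c2)c2cc(OCc3ccccc3)cc(OCc3ccccc3)c21 | intermediate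
12 | [3,5-bis(benzyloxy)phenyl]boronic acid | OB(O)c1cc(OCc2ccccc2)cc(OCc2ccccc2)c1 | starting material
13 | 5-(benzyloxy)-2-[(1S,2S,3E)-5,7-bis(benzyloxy)-2-[3,5-bis(benzyloxy)phenyl]-3-{[4-(benzyloxy)-3-methoxyphenyl]methylidene}-2,3-dihydro-1H-inden-1-yl]phenol | COc1cc(/C=C2/c3cc(OCc4ccccc4)cc(OCc4ccccc4)c3[C@H](c3ccc(OCc4ccccc4)cc3O)[C@H]2c2cc(OCc3ccccc3)cc(OCc3ccccc3)c2)ccc1OCc1ccccc1 | intermediate
14 | (1E,2S,3S)-2-(3,5-dihydroxyphenyl)-3-(2,4-dihydroxyphenyl)-1-[(4-hydroxy-3-methoxyphenyl)methylidene]-2,3-dihydro-1H-indene-4,6-diol | COc1cc(/C=C2/c3cc(O)cc(O)c3[C@H](c3ccc(O)cc3O)[C@H]2c2cc(O)cc(O)c2)ccc1O | target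

**Step count and risks**

Total step count: 7. Longest linear sequence: 7 steps (1 to 14); compounds 3, 5 and 12 enter as bought materials.

The three steps most likely to fail are steps 3, 4 and 5. Step 6 is not ranked because the same oxidative Heck reaction is established on closely related 1-aryl-3-benzylindenes.

In step 3 the electron-rich benzylic Grignard reagent 6 can undergo Wurtz coupling or conjugate addition, and alcohol 7 closes to racemic chromene on traces of acid, which would erode the selectivity of step 4. The fallback sets out from 4 and 5 and replaces carbonyl addition by carbonyl olefination. Chloride 5 and PPh3 give {[4-(benzyloxy)-3-methoxyphenyl]methyl}(triphenyl)phosphonium chloride F1. Its ylide (n-BuLi, THF) converts ketone 4 in a Wittig reaction into 5-(benzyloxy)-2-[(1E)-3-[3,5-bis(benzyloxy)-2-bromophenyl]-4-[4-(benzyloxy)-3-methoxyphenyl]buta-1,3-dien-1-yl]phenol F2, a stable achiral diene. With the chiral acid of step 4, protonation of F2 at the benzylidene carbon gives the same allyl cation and phosphoramide ion pair, and the phenol closes the ring (asymmetric hydroalkoxylation), so the route is rejoined at 8.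

In step 4 the hindered ortho-bromoaryl group may lower the enantioselectivity, and the free position ortho to the allyl cation on the dibenzyloxy ring can compete by Friedel–Crafts closure. The fallback sets out from 7 and gives up catalyst control. Pyridinium p-toluenesulfonate in CH2Cl2 at 0 °C gives racemic 7-(benzyloxy)-2-{[4-(benzyloxy)-3-methoxyphenyl]methyl}-2-[3,5-bis(benzyloxy)-2-bromophenyl]-2H-chromene F3, which is separated by preparative chromatography on a chiral stationary phase; the 2S enantiomer rejoins the route at 8.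

Step 5 is the proposed new step. Its risks are β-hydride loss from the allylpalladium intermediate to give the diene, loss of stereochemical fidelity if the allyl ether ionises without palladium, and base-induced racemisation of the indene 11. The fallback uses known chemistry only and sets out from 4. An enantioselective reductive Heck cyclisation of the 2′-bromochalcone (Pd(OAc)2, (R)-MeO-BIPHEP, HCO2H and iPr2NEt, DMF, 80 °C) gives (3S)-4,6-bis(benzyloxy)-3-[4-(benzyloxy)-2-hydroxyphenyl]-2,3-dihydro-1H-inden-1-one F4. Addition of Grignard reagent 6 (LaCl3·2LiCl, THF) gives (3S)-4,6-bis(benzyloxy)-1-{[4-(benzyloxy)-3-methoxyphenyl]methyl}-3-[4-(benzyloxy)-2-hydroxyphenyl]-2,3-dihydro-1H-inden-1-ol F5 as a mixture of C1 epimers. Acid-catalysed dehydration (TsOH, toluene, 40 °C) takes the ring hydrogen and returns to the route at 11.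

**Further compounds**

F1 | step 3 | {[4-(benzyloxy)-3-methoxyphenyl]methyl}(triphenyl)phosphonium chloride | COc1cc(C[P+](c2ccccc2)(c2ccccc2)c2ccccc2)ccc1OCc1ccccc1.[Cl-]
F2 | step 3 | 5-(benzyloxy)-2-[(1E)-3-[3,5-bis(benzyloxy)-2-bromophenyl]-4-[4-(benzyloxy)-3-methoxyphenyl]buta-1,3-dien-1-yl]phenol (mixture of isomers at the second alkene) | Oc1cc(OCc2ccccc2)ccc1/C=C/C(=Cc1ccc(OCc2ccccc2)c(OC)c1)c1cc(OCc2ccccc2)cc(OCc2ccccc2)c1Br
F3 | step 4 | racemic 7-(benzyloxy)-2-{[4-(benzyloxy)-3-methoxyphenyl]methyl}-2-[3,5-bis(benzyloxy)-2-bromophenyl]-2H-chromene | O(Cc1ccccc1)c1ccc2C=CC(Cc3ccc(OCc4ccccc4)c(OC)c3)(c3cc(OCc4ccccc4)cc(OCc4ccccc4)c3Br)Oc2c1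
F4 | step 5 | (3S)-4,6-bis(benzyloxy)-3-[4-(benzyloxy)-2-hydroxyphenyl]-2,3-dihydro-1H-inden-1-one | O=C1C[C@@H](c2ccc(OCc3ccccc3)cc2O)c2c(OCc3ccccc3)cc(OCc3ccccc3)cc21
F5 | step 5 | (3S)-4,6-bis(benzyloxy)-1-{[4-(benzyloxy)-3-methoxyphenyl]methyl}-3-[4-(benzyloxy)-2-hydroxyphenyl]-2,3-dihydro-1H-inden-1-ol (both C1 epimers) | OC1(Cc2ccc(OCc3ccccc3)c(OC)c2)C[C@@H](c2ccc(OCc3ccccc3)cc2O)c2c(OCc3ccccc3)cc(OCc3ccccc3)cc21
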